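The plan rests on opening rings A and B of the trans-decalin at C4–C5 and C9–C10, so that the quaternary centres C4 and C10, the C9 stereocentre and the C8(17) methylene derive from an acyclic E,E-diene β-keto ester whose single stereocentre is the C6 carbinol. One oxidative radical cascade closes both rings, sets C4, C5, C9 and C10 from C6 and leaves the exocyclic alkene. The precursor, a methyl 2-methyl-3-oxotrideca-6,10-dienoate bearing silyl ethers at C6 and C12 (labdane numbering), comes from (S)-benzyl glycidyl ether by alkyne carboalumination, Wittig olefination and acetoacetate dianion alkylation; C3 deoxygenation and Z-diene construction follow.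

Key step: step 10

Remark: labdane numbering is used for all carbon atoms; bicyclic compounds belong to the normal series (H-5 α, H-9 α, CH3-10 β, CO2Me at C4 β and axial); keto ester 15 is used as the mixture of epimers at its enolisable C4, and the transient radicals of step 10 carry no number.

Step 1
Reactants: 1 (S)-benzyl glycidyl ether
Product: 2 (S)-1-(benzyloxy)pent-4-yn-2-ol
Conditions: LiC≡CH·H2NCH2CH2NH2, DMSO, 0 °C → rt; then H2O
Reagents that add atoms: lithium acetylide–ethylenediamine complex, [Li+].[C-]#C.NCCN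
Why: SN2 epoxide opening by the acetylide at the unhindered CH2 terminus (C7) leaves the purchased C6 stereocentre untouched and delivers the C8≡C9 alkyne.

Step 2
Reactants: 2 (S)-1-(benzyloxy)pent-4-yn-2-ol
Product: 3 (S)-1-(benzyloxy)-2-[(tert-butyldimethylsilyl)oxy]pent-4-yne
Conditions: TBSCl, imidazole, DMF, rt
Reagents that add atoms: tert-butyldimethylsilyl chloride, CC(C)(C)[Si](C)(C)Cl
Why: Imidazole-promoted silylation of the secondary alcohol masks the C6 oxygen for the organoaluminium, hydride and enolate steps that follow.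

Step 3
Reactants: 3 (S)-1-(benzyloxy)-2-[(tert-butyldimethylsilyl)oxy]pent-4-yne
Product: 6 (3E,6S)-7-(benzyloxy)-6-[(tert-butyldimethylsilyl)oxy]-4-methylhept-3-en-1-ol, via the alkenyldimethylalane 4 (not isolated), via the lithium alkenylaluminate 5 (not isolated)
Conditions: AlMe3 (3 equiv), Cp2ZrCl2 (0.25 equiv), CH2Cl2, 0 °C → rt; volatiles removed; n-BuLi, hexane–THF, −78 → 0 °C; ethylene oxide, 0 °C → rt; aq. potassium sodium tartrate
Reagents that add atoms: trimethylaluminium, C[Al](C)C; ethylene oxide, C1CO1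
Why: Zirconium-catalysed syn-carboalumination (Negishi) puts CH3 on C8 and aluminium on C9, and the derived aluminate opens ethylene oxide with retention at the alkenyl carbon, so the E geometry of C8=C9 and the C11–C12 arm are fixed together.

Step 4
Reactants: 6 (3E,6S)-7-(benzyloxy)-6-[(tert-butyldimethylsilyl)oxy]-4-methylhept-3-en-1-ol
Product: 7 (2S,4E)-1-(benzyloxy)-2-[(tert-butyldimethylsilyl)oxy]-4-methyl-7-[(triisopropylsilyl)oxy]hept-4-ene
Conditions: TIPSCl, imidazole, DMF, rt
Reagents that add atoms: triisopropylsilyl chloride, CC(C)[Si](Cl)(C(C)C)C(C)C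
Why: Silylation of the primary alcohol with a group that withstands arene radical anions, strong base and acetic acid protects C12 up to the end game.

Step 5
Reactants: 7 (2S,4E)-1-(benzyloxy)-2-[(tert-butyldimethylsilyl)oxy]-4-methyl-7-[(triisopropylsilyl)oxy]hept-4-ene
Product: 8 (2S,4E)-2-[(tert-butyldimethylsilyl)oxy]-4-methyl-7-[(triisopropylsilyl)oxy]hept-4-en-1-ol
Conditions: Li, 4,4′-di-tert-butylbiphenyl, THF, 0 °C (gives LiDBB); then 7, −78 °C; H2O at −78 °C
Reagents that add atoms: none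
Why: Single-electron reductive debenzylation by the arene radical anion spares the isolated trisubstituted alkene and both silyl ethers, and the cold quench forestalls 1,2-silyl migration to the new alkoxide.

Step 6
Reactants: 8 (2S,4E)-2-[(tert-butyldimethylsilyl)oxy]-4-methyl-7-[(triisopropylsilyl)oxy]hept-4-en-1-ol
Product: 10 ethyl (2E,4S,6E)-4-[(tert-butyldimethylsilyl)oxy]-2,6-dimethyl-9-[(triisopropylsilyl)oxy]nona-2,6-dienoate, via the α-silyloxy aldehyde 9 (not isolated)
Conditions: PhI(OAc)2, TEMPO (10 mol %), CH2Cl2, rt; then Ph3P=C(CH3)CO2Et (2.5 equiv), rt → 40 °C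
Reagents that add atoms: ethyl 2-(triphenylphosphoranylidene)propanoate, CCOC(=O)C(C)=P(c1ccccc1)(c1ccccc1)c1ccccc1
Why: Oxoammonium oxidation gives the epimerisable aldehyde under non-basic conditions and the stabilised α-methyl ylide traps it at once in a Wittig olefination that should give the E trisubstituted C5=C10 alkene.

Step 7
Reactants: 10 ethyl (2E,4S,6E)-4-[(tert-butyldimethylsilyl)oxy]-2,6-dimethyl-9-[(triisopropylsilyl)oxy]nona-2,6-dienoate
Product: 11 (2E,4S,6E)-4-[(tert-butyldimethylsilyl)oxy]-2,6-dimethyl-9-[(triisopropylsilyl)oxy]nona-2,6-dien-1-ol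
Conditions: i-Bu2AlH (2.5 equiv), CH2Cl2, −78 °C; aq. potassium sodium tartrate
Reagents that add atoms: none
Why: 1,2-Reduction of the enoate by the aluminium hydride gives the C1 allylic alcohol without touching the alkene geometry or the silyl ethers.

Step 8
Reactants: 11 (2E,4S,6E)-4-[(tert-butyldimethylsilyl)oxy]-2,6-dimethyl-9-[(triisopropylsilyl)oxy]nona-2,6-dien-1-ol
Product: 12 (2E,4S,6E)-1-bromo-4-[(tert-butyldimethylsilyl)oxy]-2,6-dimethyl-9-[(triisopropylsilyl)oxy]nona-2,6-diene
Conditions: CBr4, PPh3, CH2Cl2, 0 °C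
Reagents that add atoms: carbon tetrabromide, BrC(Br)(Br)Br
Why: Appel bromination converts the primary allylic alcohol by SN2 displacement of the oxyphosphonium, without allylic transposition.

Step 9
Reactants: 12 (2E,4S,6E)-1-bromo-4-[(tert-butyldimethylsilyl)oxy]-2,6-dimethyl-9-[(triisopropylsilyl)oxy]nona-2,6-diene; 13 methyl 2-methyl-3-oxobutanoate
Product: 15 methyl (6E,8S,10E)-8-[(tert-butyldimethylsilyl)oxy]-2,6,10-trimethyl-3-oxo-13-[(triisopropylsilyl)oxy]trideca-6,10-dienoate, via the lithium sodium dianion 14 (not isolated)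
Conditions: 13, NaH, THF, 0 °C; n-BuLi, 0 °C; then 12, 0 °C; aq. HCl
Reagents that add atoms: none
Why: Acetoacetate dianion alkylation (Weiler) takes place at the more basic terminal carbanion, which displaces the allylic bromide by SN2 and forms C1–C2.

Step 10
Reactants: 15 methyl (6E,8S,10E)-8-[(tert-butyldimethylsilyl)oxy]-2,6,10-trimethyl-3-oxo-13-[(triisopropylsilyl)oxy]trideca-6,10-dienoate
Product: 16 methyl 6α-[(tert-butyldimethylsilyl)oxy]-3-oxo-12-[(triisopropylsilyl)oxy]-13,14,15,16-tetranorlabd-8(17)-en-19-oate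
Conditions: Mn(OAc)3·2H2O (2.2 equiv), Cu(OAc)2·H2O (1 equiv), degassed AcOH, 20 °C
Reagents that add atoms: none
Why: Mn(OAc)3 converts the α-methyl β-keto ester into its manganese enolate and electron transfer to trivalent manganese gives the electrophilic tertiary C4 radical, which adds to C5; the tertiary C10 radical adds to C9, and the tertiary C8 radical is captured by Cu(OAc)2 as an alkylcopper species (trivalent copper) that loses a C17 hydrogen by β-hydride elimination, the monovalent copper being reoxidised by Mn(OAc)3. The closest known reaction type is the Mn(OAc)3/Cu(OAc)2 oxidative free-radical polyene cyclization of α-alkyl β-keto esters to trans-fused decalones with an exocyclic methylene. Ring A closes in the 6-endo-trig mode (C4 onto C5 of the trisubstituted C5=C10 alkene) and ring B likewise 6-endo-trig (C10 onto C9), each through a chair. C4 is set by the chair that carries the ester axial with the ketone in the ring, C5 and C10 by the chair–chair array that gives the trans fusion with CH3-10 axial, and C9 by the E geometry of C8=C9, which places C11 equatorial. The step needs facial selectivity at C5 relative to C6: allylic 1,3-strain with the C10 methyl should hold H-6 in the alkene plane, the electron-poor radical should then approach anti to the C6–C7 bond with the C–O bond turned outward, and this is the folding that leaves the silyloxy group equatorial (6α) on ring B. The C8=C17 alkene is expected over endocyclic isomers because the copper-mediated elimination prefers the least hindered hydrogen.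

Step 11
Reactants: 16 methyl 6α-[(tert-butyldimethylsilyl)oxy]-3-oxo-12-[(triisopropylsilyl)oxy]-13,14,15,16-tetranorlabd-8(17)-en-19-oate
Product: 17 methyl 6α-[(tert-butyldimethylsilyl)oxy]-3-(tosylhydrazono)-12-[(triisopropylsilyl)oxy]-13,14,15,16-tetranorlabd-8(17)-en-19-oate
Conditions: TsNHNH2, EtOH, 70 °C
Reagents that add atoms: 4-methylbenzenesulfonohydrazide, Cc1ccc(cc1)S(=O)(=O)NN
Why: Condensation to the tosylhydrazone occurs at the only ketone, as is usual for 3-oxo terpenoids with a quaternary C4.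

Step 12
Reactants: 17 methyl 6α-[(tert-butyldimethylsilyl)oxy]-3-(tosylhydrazono)-12-[(triisopropylsilyl)oxy]-13,14,15,16-tetranorlabd-8(17)-en-19-oate
Product: 19 methyl 6α-[(tert-butyldimethylsilyl)oxy]-12-[(triisopropylsilyl)oxy]-13,14,15,16-tetranorlabd-8(17)-en-19-oate, via the N-borylated tosylhydrazide 18 (not isolated)
Conditions: catecholborane, CHCl3, 0 °C → rt; then NaOAc·3H2O, 60 °C
Reagents that add atoms: none
Why: Kabalka's catecholborane variant of the Caglioti tosylhydrazone reduction adds hydride to C=N, acetate then triggers loss of sulfinate and nitrogen to leave CH2 at C3, with esters, silyl ethers and the 1,1-disubstituted alkene untouched.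

Step 13
Reactants: 19 methyl 6α-[(tert-butyldimethylsilyl)oxy]-12-[(triisopropylsilyl)oxy]-13,14,15,16-tetranorlabd-8(17)-en-19-oate
Product: 20 methyl 6α,12-dihydroxy-13,14,15,16-tetranorlabd-8(17)-en-19-oate
Conditions: Bu4NF, THF, rt → 45 °C
Reagents that add atoms: none
Why: Fluoride-induced desilylation frees both alcohols; the 6α-hydroxyl is trans to the axial C19 ester and so cannot lactonise.

Step 14
Reactants: 20 methyl 6α,12-dihydroxy-13,14,15,16-tetranorlabd-8(17)-en-19-oate
Product: 21 methyl 6α-hydroxy-12-oxo-13,14,15,16-tetranorlabd-8(17)-en-19-oate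
Conditions: PhI(OAc)2, TEMPO (10 mol %), CH2Cl2, rt
Reagents that add atoms: none
Why: The hindered oxoammonium oxidant (TEMPO/PhI(OAc)2 oxidation) discriminates the primary C12 alcohol from the congested secondary C6 alcohol and stops at the aldehyde.

Step 15
Reactants: 21 methyl 6α-hydroxy-12-oxo-13,14,15,16-tetranorlabd-8(17)-en-19-oate
Product: 22 methyl 6α-acetoxy-12-oxo-13,14,15,16-tetranorlabd-8(17)-en-19-oate
Conditions: Ac2O, pyridine, DMAP (cat.), CH2Cl2, 0 °C → rt
Reagents that add atoms: acetic anhydride, CC(=O)OC(C)=O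
Why: DMAP-catalysed acylation installs the C6 acetate of the target and removes the only acidic proton before the ylide step.

Step 16
Reactants: 22 methyl 6α-acetoxy-12-oxo-13,14,15,16-tetranorlabd-8(17)-en-19-oate
Product: 23 methyl (12Z)-6α-acetoxy-13-iodo-14,15-dinorlabda-8(17),12-dien-19-oate
Conditions: EtPPh3I, n-BuLi, THF, rt; I2, −78 °C; NaN(SiMe3)2, −20 °C; then 22, −78 → −20 °C
Reagents that add atoms: ethyltriphenylphosphonium iodide, CC[P+](c1ccccc1)(c1ccccc1)c1ccccc1.[I-]; iodine, II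
Why: Stork–Zhao-type Wittig olefination with the α-iodoethylidene ylide proceeds under kinetic control through the cis oxaphosphetane, which should place iodine cis to C11 (12Z) and supplies C13 and its methyl group.

Step 17
Reactants: 23 methyl (12Z)-6α-acetoxy-13-iodo-14,15-dinorlabda-8(17),12-dien-19-oate
Product: 24 methyl (12Z)-6α-acetoxylabda-8(17),12,14-trien-19-oate
Conditions: CH2=CHSnBu3, PdCl2(MeCN)2 (5 mol %), DMF, rt, dark
Reagents that add atoms: tributyl(vinyl)stannane, C=C[Sn](CCCC)(CCCC)CCCC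
Why: Stille coupling (oxidative addition of zerovalent palladium formed in situ, transmetalation, reductive elimination) replaces iodine by vinyl with retention of the alkene geometry under neutral conditions that the acetate tolerates.

Compound list
1 | (S)-benzyl glycidyl ether | C(OCc1ccccc1)[C@@H]1CO1 | starting material
2 | (S)-1-(benzyloxy)pent-4-yn-2-ol | C#CC[C@H](O)COCc1ccccc1 | intermediate
3 | (S)-1-(benzyloxy)-2-[(tert-butyldimethylsilyl)oxy]pent-4-yne | C#CC[C@H](O[Si](C)(C)C(C)(C)C)COCc1ccccc1 | intermediate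
4 | [(1E,4S)-5-(benzyloxy)-4-[(tert-butyldimethylsilyl)oxy]-2-methylpent-1-enyl]dimethylalane | C[Al](C)/C=C(\C)C[C@H](O[Si](C)(C)C(C)(C)C)COCc1ccccc1 | intermediate
5 | lithium butyl[(1E,4S)-5-(benzyloxy)-4-[(tert-butyldimethylsilyl)oxy]-2-methylpent-1-enyl]dimethylaluminate | [Li+].CCCC[Al-](C)(C)/C=C(\C)C[C@H](O[Si](C)(C)C(C)(C)C)COCc1ccccc1 | intermediate
6 | (3E,6S)-7-(benzyloxy)-6-[(tert-butyldimethylsilyl)oxy]-4-methylhept-3-en-1-ol | OCC/C=C(\C)C[C@H](O[Si](C)(C)C(C)(C)C)COCc1ccccc1 | intermediate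
7 | (2S,4E)-1-(benzyloxy)-2-[(tert-butyldimethylsilyl)oxy]-4-methyl-7-[(triisopropylsilyl)oxy]hept-4-ene | CC(C)[Si](C(C)C)(C(C)C)OCC/C=C(\C)C[C@H](O[Si](C)(C)C(C)(C)C)COCc1ccccc1 | intermediate
8 | (2S,4E)-2-[(tert-butyldimethylsilyl)oxy]-4-methyl-7-[(triisopropylsilyl)oxy]hept-4-en-1-ol | CC(C)[Si](C(C)C)(C(C)C)OCC/C=C(\C)C[C@H](O[Si](C)(C)C(C)(C)C)CO | intermediate
9 | (2S,4E)-2-[(tert-butyldimethylsilyl)oxy]-4-methyl-7-[(triisopropylsilyl)oxy]hept-4-enal | CC(C)[Si](C(C)C)(C(C)C)OCC/C=C(\C)C[C@H](O[Si](C)(C)C(C)(C)C)C=O | intermediate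
10 | ethyl (2E,4S,6E)-4-[(tert-butyldimethylsilyl)oxy]-2,6-dimethyl-9-[(triisopropylsilyl)oxy]nona-2,6-dienoate | CCOC(=O)/C(C)=C/[C@@H](O[Si](C)(C)C(C)(C)C)C/C(C)=C/CCO[Si](C(C)C)(C(C)C)C(C)C | intermediate
11 | (2E,4S,6E)-4-[(tert-butyldimethylsilyl)oxy]-2,6-dimethyl-9-[(triisopropylsilyl)oxy]nona-2,6-dien-1-ol | OC/C(C)=C/[C@@H](O[Si](C)(C)C(C)(C)C)C/C(C)=C/CCO[Si](C(C)C)(C(C)C)C(C)C | intermediate
12 | (2E,4S,6E)-1-bromo-4-[(tert-butyldimethylsilyl)oxy]-2,6-dimethyl-9-[(triisopropylsilyl)oxy]nona-2,6-diene | BrC/C(C)=C/[C@@H](O[Si](C)(C)C(C)(C)C)C/C(C)=C/CCO[Si](C(C)C)(C(C)C)C(C)C | intermediate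
13 | methyl 2-methyl-3-oxobutanoate (methyl 2-methylacetoacetate) | COC(=O)C(C)C(C)=O | starting material
14 | lithium sodium dianion of methyl 2-methyl-3-oxobutanoate | [Li+].[Na+].[CH2-]C(=O)[C-](C)C(=O)OC | intermediate
15 | methyl (6E,8S,10E)-8-[(tert-butyldimethylsilyl)oxy]-2,6,10-trimethyl-3-oxo-13-[(triisopropylsilyl)oxy]trideca-6,10-dienoate (C2 epimers) | COC(=O)C(C)C(=O)CC/C(C)=C/[C@@H](O[Si](C)(C)C(C)(C)C)C/C(C)=C/CCO[Si](C(C)C)(C(C)C)C(C)C | intermediate
16 | methyl 6α-[(tert-butyldimethylsilyl)oxy]-3-oxo-12-[(triisopropylsilyl)oxy]-13,14,15,16-tetranorlabd-8(17)-en-19-oate | CC(C)[Si](C(C)C)(C(C)C)OCC[C@H]1C(=C)C[C@H](O[Si](C)(C)C(C)(C)C)[C@@H]2[C@]1(C)CCC(=O)[C@]2(C)C(=O)OC | intermediate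
17 | methyl 6α-[(tert-butyldimethylsilyl)oxy]-3-(tosylhydrazono)-12-[(triisopropylsilyl)oxy]-13,14,15,16-tetranorlabd-8(17)-en-19-oate | CC(C)[Si](C(C)C)(C(C)C)OCC[C@H]1C(=C)C[C@H](O[Si](C)(C)C(C)(C)C)[C@@H]2[C@]1(C)CCC(=NNS(=O)(=O)c3ccc(C)cc3)[C@]2(C)C(=O)OC | intermediate
18 | methyl 3-[1-(1,3,2-benzodioxaborol-2-yl)-2-tosylhydrazinyl]-6α-[(tert-butyldimethylsilyl)oxy]-12-[(triisopropylsilyl)oxy]-13,14,15,16-tetranorlabd-8(17)-en-19-oate | CC(C)[Si](C(C)C)(C(C)C)OCC[C@H]1C(=C)C[C@H](O[Si](C)(C)C(C)(C)C)[C@@H]2[C@]1(C)CCC(N(NS(=O)(=O)c3ccc(C)cc3)B3Oc4ccccc4O3)[C@]2(C)C(=O)OC | intermediate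
19 | methyl 6α-[(tert-butyldimethylsilyl)oxy]-12-[(triisopropylsilyl)oxy]-13,14,15,16-tetranorlabd-8(17)-en-19-oate | CC(C)[Si](C(C)C)(C(C)C)OCC[C@H]1C(=C)C[C@H](O[Si](C)(C)C(C)(C)C)[C@@H]2[C@]1(C)CCC[C@]2(C)C(=O)OC | intermediate
20 | methyl 6α,12-dihydroxy-13,14,15,16-tetranorlabd-8(17)-en-19-oate | OCC[C@H]1C(=C)C[C@H](O)[C@@H]2[C@]1(C)CCC[C@]2(C)C(=O)OC | intermediate
21 | methyl 6α-hydroxy-12-oxo-13,14,15,16-tetranorlabd-8(17)-en-19-oate | O=CC[C@H]1C(=C)C[C@H](O)[C@@H]2[C@]1(C)CCC[C@]2(C)C(=O)OC | intermediate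
22 | methyl 6α-acetoxy-12-oxo-13,14,15,16-tetranorlabd-8(17)-en-19-oate | O=CC[C@H]1C(=C)C[C@H](OC(C)=O)[C@@H]2[C@]1(C)CCC[C@]2(C)C(=O)OC | intermediate
23 | methyl (12Z)-6α-acetoxy-13-iodo-14,15-dinorlabda-8(17),12-dien-19-oate | C/C(I)=C/C[C@H]1C(=C)C[C@H](OC(C)=O)[C@@H]2[C@]1(C)CCC[C@]2(C)C(=O)OC | intermediate
24 | methyl (12Z)-6α-acetoxylabda-8(17),12,14-trien-19-oate | C=C/C(C)=C\C[C@H]1C(=C)C[C@H](OC(C)=O)[C@@H]2[C@]1(C)CCC[C@]2(C)C(=O)OC | target

Total step count: 17. Longest linear sequence: 17 steps (1 → 24); 13 enters at step 9.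

Steps most likely to fail

Step 10. What may go wrong is weak facial discrimination in the first ring closure (approach of the C4 radical syn instead of anti to the C6–C7 bond, giving the decalin of opposite absolute sense with an axial silyloxy group), or acid-induced loss of the allylic silyl ether before cyclization. The fallback moves the stereocontrol to the small, acid-stable and more electron-withdrawing acetoxy group that the target needs anyway, and sets out from 15. HF·pyridine in THF should remove both silyl groups to give the diol keto ester F1. TIPSCl and imidazole at 0 °C should silylate only the primary alcohol to give the C6 alcohol F2, and Ac2O in pyridine gives the C6 acetate F3. The same Mn(OAc)3/Cu(OAc)2 treatment should then give the acetoxy decalone F4. Tosylhydrazone formation gives F5 and catecholborane/NaOAc reduction gives the deoxygenated acetate F6. Bu4NF buffered with AcOH frees the primary alcohol F7, and TEMPO/PhI(OAc)2 oxidation returns the route at 22.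

Step 12. What may go wrong is sluggish hydride delivery to the neopentyl C3 hydrazone and competing elimination toward a C2=C3 alkene. The fallback replaces hydrazone chemistry by radical deoxygenation and sets out from 16. NaBH4 in MeOH at 0 °C should give the C3 alcohol F8 (expected 3β; either epimer serves). Phenyl chlorothionoformate with pyridine and DMAP, chosen to avoid a retro-aldol-prone alkoxide, gives the thionocarbonate F9. Barton–McCombie reduction with Bu3SnH and AIBN in toluene at 90 °C returns the route at 19.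

Step 16. What may go wrong is erosion of Z selectivity and low conversion through decomposition or protonation of the hindered iodo ylide. The fallback builds the same alkene by stereoselective cross-coupling and sets out from 22. Ramirez olefination (CBr4, PPh3, CH2Cl2, 0 °C) gives the 13,13-dibromoalkene F10. Palladium-catalysed Negishi monomethylation (Me2Zn, PdCl2(DPEphos), THF), which is selective for the bromine trans to C11, should give the (12Z)-13-bromoalkene F11. Stille coupling with tributyl(vinyl)stannane (Pd(P(t-Bu)3)2, CsF, dioxane) with retention returns the route at 24.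

Further compounds
F1 | step 10 | methyl (6E,8S,10E)-8,13-dihydroxy-2,6,10-trimethyl-3-oxotrideca-6,10-dienoate (diol keto ester) | COC(=O)C(C)C(=O)CC/C(C)=C/[C@@H](O)C/C(C)=C/CCO
F2 | step 10 | methyl (6E,8S,10E)-8-hydroxy-2,6,10-trimethyl-3-oxo-13-[(triisopropylsilyl)oxy]trideca-6,10-dienoate (C6 alcohol) | COC(=O)C(C)C(=O)CC/C(C)=C/[C@@H](O)C/C(C)=C/CCO[Si](C(C)C)(C(C)C)C(C)C
F3 | step 10 | methyl (6E,8S,10E)-8-acetoxy-2,6,10-trimethyl-3-oxo-13-[(triisopropylsilyl)oxy]trideca-6,10-dienoate (C6 acetate) | COC(=O)C(C)C(=O)CC/C(C)=C/[C@@H](OC(C)=O)C/C(C)=C/CCO[Si](C(C)C)(C(C)C)C(C)C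
F4 | step 10 | methyl 6α-acetoxy-3-oxo-12-[(triisopropylsilyl)oxy]-13,14,15,16-tetranorlabd-8(17)-en-19-oate (acetoxy decalone) | CC(C)[Si](C(C)C)(C(C)C)OCC[C@H]1C(=C)C[C@H](OC(C)=O)[C@@H]2[C@]1(C)CCC(=O)[C@]2(C)C(=O)OC
F5 | step 10 | methyl 6α-acetoxy-3-(tosylhydrazono)-12-[(triisopropylsilyl)oxy]-13,14,15,16-tetranorlabd-8(17)-en-19-oate | CC(C)[Si](C(C)C)(C(C)C)OCC[C@H]1C(=C)C[C@H](OC(C)=O)[C@@H]2[C@]1(C)CCC(=NNS(=O)(=O)c3ccc(C)cc3)[C@]2(C)C(=O)OC
F6 | step 10 | methyl 6α-acetoxy-12-[(triisopropylsilyl)oxy]-13,14,15,16-tetranorlabd-8(17)-en-19-oate (deoxygenated acetate) | CC(C)[Si](C(C)C)(C(C)C)OCC[C@H]1C(=C)C[C@H](OC(C)=O)[C@@H]2[C@]1(C)CCC[C@]2(C)C(=O)OC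
F7 | step 10 | methyl 6α-acetoxy-12-hydroxy-13,14,15,16-tetranorlabd-8(17)-en-19-oate (primary alcohol) | OCC[C@H]1C(=C)C[C@H](OC(C)=O)[C@@H]2[C@]1(C)CCC[C@]2(C)C(=O)OC
F8 | step 12 | methyl 6α-[(tert-butyldimethylsilyl)oxy]-3β-hydroxy-12-[(triisopropylsilyl)oxy]-13,14,15,16-tetranorlabd-8(17)-en-19-oate (C3 alcohol) | CC(C)[Si](C(C)C)(C(C)C)OCC[C@H]1C(=C)C[C@H](O[Si](C)(C)C(C)(C)C)[C@@H]2[C@]1(C)CC[C@H](O)[C@]2(C)C(=O)OC
F9 | step 12 | methyl 6α-[(tert-butyldimethylsilyl)oxy]-3β-[(phenoxycarbonothioyl)oxy]-12-[(triisopropylsilyl)oxy]-13,14,15,16-tetranorlabd-8(17)-en-19-oate (thionocarbonate) | CC(C)[Si](C(C)C)(C(C)C)OCC[C@H]1C(=C)C[C@H](O[Si](C)(C)C(C)(C)C)[C@@H]2[C@]1(C)CC[C@H](OC(=S)Oc3ccccc3)[C@]2(C)C(=O)OC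
F10 | step 16 | methyl 6α-acetoxy-13,13-dibromo-14,15,16-trinorlabda-8(17),12-dien-19-oate (13,13-dibromoalkene) | BrC(Br)=CC[C@H]1C(=C)C[C@H](OC(C)=O)[C@@H]2[C@]1(C)CCC[C@]2(C)C(=O)OC
F11 | step 16 | methyl (12Z)-6α-acetoxy-13-bromo-14,15-dinorlabda-8(17),12-dien-19-oate ((12Z)-13-bromoalkene) | C/C(Br)=C/C[C@H]1C(=C)C[C@H](OC(C)=O)[C@@H]2[C@]1(C)CCC[C@]2(C)C(=O)OC
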